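Each new flask holds 0.37 M substrate and between 0.250 M and 0.800 M coupling partner, and I want the amount of target after 3.0 h.

all flasks: substrate 0.37 M

| run | coupling partner | remark | time |
|---|---|---|---|
| birch | 0.28 M | run made earlier |  |
| maple | 1.1 M | run made earlier |  |
| Friday's | 0.250 M |  | 3.0 h |
| Tuesday's | 0.400 M |  | 3.0 h |
| Wednesday's | 0.600 M |  | 3.0 h |
| Thursday's | 0.800 M |  | 3.0 h |

| run | time / min | target / % | substrate / % |
|---|---|---|---|
| birch | 15.0 | 1.7 | 10.6 |
| birch | 30.0 | 4.2 | 0 |
| birch | 50.0 | 7.9 | 0 |
| birch | 60.0 | 9.7 | 0.3 |
| birch | 80.0 | 14.1 | 0 |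
| birch | 90.0 | 15.2 | 1.0 |
| maple | 6.00 | 1.5 | 37.9 |
| maple | 20.0 | 3.2 | 3.1 |
| maple | 30.0 | 6.7 | 0.4 |
| maple | 50.0 | 7.6 | 0 |
| maple | 60.0 | 9.9 | 0 |
| maple | 90.0 | 14.1 | 0 |

(readings scatter by 1 percentage point)

1. amount of target at the end, in percent of the substrate charged for Friday's, Tuesday's, Wednesday's, Thursday's, in this order
2. the shape of the row from first to last (falls all the way / rises all the way / falls, then rises / hardly changes / rises, then falls)

- the analysis behind the earlier runs scatters by 1 percentage point, standard deviation
- "hardly changes" means that all values lie within two and a half points (for a concentration: within two and a half percent of the largest)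

I reckon with the fraction left, not the fraction made.

1. Partner charge. By hand, more coupling partner gives more target if it enters the slow step. The last readings of the two earlier runs do not show this: at 90.0 min, birch with [coupling partner] = 0.28 M reads 15.2% target, and maple with 1.1 M reads 14.1%. That is a gap of 1.1 percentage points for a factor of 3.93 in charge, against a scatter of 1 point per reading.

2. Waiting material. In maple at 30.0 min, substrate reads 0.4% and target 6.7%, so by these readings 92.9% of the charge is in neither form. I take this pool to be material on its way to target.

3. Time. By hand, a straight line doubles the target from 90.0 min to 3.0 h. I prefer the fraction left per 90.0 min, the share of the charge not yet target at that time, read as the mean of the two runs: 0.854. If the pool empties first-order, each further 90.0 min multiplies by this same fraction. So at 3.0 h I expect 27.2% target in each new flask, which is 0.101 M, less than Friday's 0.250 M partner. My row is flat.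

The forecast gives 29%, 29%, 29%, 29%, shape hardly changes, on the ground that “a slow step from an intermediate pool sets the rate”. Its number stands above mine; the flat row is common to both.

The flasks give 28.0%, 28.0%, 28.0%, 28.0%: the row hardly changes.

    substrate → intermediate (k = 0.00240 s⁻¹)
    substrate → side product (k = 1.50 × 10⁻⁴ s⁻¹)
    intermediate → target (k = 3.40 × 10⁻⁵ s⁻¹)
    2 coupling partner → homo dimer (k = 1.00 × 10⁻⁴ M⁻¹ s⁻¹)

At 3.00 h, Thursday's keeps 36.7% of its coupling partner and Friday's 64.9%, yet the homo dimer step leaves the target where it is. In Friday's, the intermediate goes from 79.4% at 1.50 h to 66.1% at 3.00 h, a fraction left of 0.832 over 90.0 min, beside my 0.854. Carrying 0.854 per 90.0 min from Thursday's 66.1% at 3.00 h to 30.0 h gives 3.82% intermediate, and Thursday's holds 2.43%.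

The runs come from a simulation for an exercise, and the scatter is random.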